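**Strategy.** Everything rests on cutting C1–C8a of the tetralin's saturated ring (C1, C2, C3, C4, C4a, C8a). That cut unmasks a hidden twofold-symmetric (R,R)-2,3-dimethyl-1,4-diarylbutane. The trans-dimethyl chain C1–C4 lies between two identical guaiacyl rings, so both benzylic CH2 groups and both phenols are homotopic. The key step is a dehydrogenative closure of its monobenzyl ether. Ag2O converts the single free guaiacol into a p-quinone methide, making C1 electrophilic, and acid lets C8a (para to OMe of the benzylated ring) add. One operation joins two C–H carbons, sets C1 trans to the C2 methyl, and leaves free exactly the phenol that then takes the lactate-derived 8-O-4' chain.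

Key step: step 6

Numbering used below: tetralin C1 (aryl-bearing) to C8a. Ring A is the fused arene, ring B the pendant arene and ring C the side-chain arene. C7'' is the carbinol carbon and C8'' the ether carbon of the side chain.

**Step 1**
Reactants: 1 (R)-4-benzyl-3-propanoyl-1,3-oxazolidin-2-one (two molecules)
Product: 3 (2S,3S)-1,4-bis[(4R)-4-benzyl-2-oxo-1,3-oxazolidin-3-yl]-2,3-dimethylbutane-1,4-dione, via lithium Z-enolate 2 (not isolated)
Conditions: LDA, THF, −78 °C; then anhydrous CuCl2, DMF–THF, −78 → 0 °C
Reagents that add atoms: lithium diisopropylamide, CC(C)[N-]C(C)C.[Li+] (lithium, held only in 2)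
Why: Oxidative enolate homocoupling of a chiral N-acyloxazolidinone: Cu(II) oxidises the chelated Z-enolate 2 and each new C–C terminus forms on the enolate face away from the benzyl group, so both new stereocentres (later C2 and C3 of the tetralin) should be set S,S by the (R)-auxiliary, in the same sense as in its alkylations.

**Step 2**
Reactants: 3 bis-imide
Product: 4 (2S,3S)-2,3-dimethylbutane-1,4-diol
Conditions: LiBH4 (excess), H2O (1 equiv per imide), Et2O–THF, 0 °C
Reagents that add atoms: none
Why: Reductive cleavage of the N-acyloxazolidinones by LiBH4 takes place at the exocyclic carbonyl groups only, touches neither stereocentre and returns the auxiliary.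

**Step 3**
Reactants: 4 diol
Product: 5 (2S,3S)-2,3-dimethylbutane-1,4-diyl bis(4-methylbenzenesulfonate)
Conditions: TsCl (excess), pyridine, 0 °C
Reagents that add atoms: p-toluenesulfonyl chloride, Cc1ccc(cc1)S(=O)(=O)Cl
Why: Plain tosylation of two primary alcohols; excess TsCl at low temperature tosylates the second hydroxyl before the monotosylate can close to a tetrahydrofuran.

**Step 4**
Reactants: 5 ditosylate; 6 1-(benzyloxy)-4-bromo-2-methoxybenzene (two molecules)
Product: 8 (2R,3R)-1,4-bis[4-(benzyloxy)-3-methoxyphenyl]-2,3-dimethylbutane, via Grignard reagent 7 (not isolated)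
Conditions: 6, Mg, THF; then 5, Li2CuCl4 (cat.), THF, 0 °C → rt
Reagents that add atoms: magnesium, [Mg] (held only in 7)
Why: Copper-catalysed Grignard–tosylate cross-coupling (Kochi–Schlosser type) at two primary carbons; the stereocentres are one carbon away and keep their geometry, and the descriptors change from S,S to R,R only through the CIP priorities.

**Step 5**
Reactants: 8 dibenzyl ether
Product: 9 4-{(2R,3R)-4-[4-(benzyloxy)-3-methoxyphenyl]-2,3-dimethylbutyl}-2-methoxyphenol
Conditions: H2 (1 atm), 5% Pd/C, EtOAc, rt, stopped after uptake of about one equivalent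
Reagents that add atoms: none
Why: Catalytic hydrogenolysis of an aryl benzyl ether stopped early; the two benzyl ethers are homotopic, so loss of either gives the same 9, the outcome is statistical, and recovered 8 is separated from the phenol by polarity and recycled.

**Step 6**
Reactants: 9 monobenzyl ether
Product: 11 4-[(1S,2S,3R)-7-(benzyloxy)-6-methoxy-2,3-dimethyl-1,2,3,4-tetrahydronaphthalen-1-yl]-2-methoxyphenol, via p-quinone methide 10 (not isolated)
Conditions: Ag2O, 4 Å MS, CH2Cl2, rt, dark; filter (Celite); then TFA (cat.), −40 → 0 °C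
Reagents that add atoms: none
Why: Ag2O takes two electrons and two protons from the only free guaiacol (ring B) and gives p-quinone methide 10, in which C1 is the electrophilic terminus; after the silver is filtered off, catalytic TFA protonates the quinone methide oxygen, C8a of ring A attacks C1, and loss of the C8a proton rearomatises both rings and returns the acid. The closest known reaction type is the p-quinone methide initiated Friedel–Crafts cyclisation of 4-alkylphenols (Ag2O, then acid), the laboratory counterpart of aryltetralin lignan biogenesis. The single ring formed closes 6-exo-trig with respect to the exocyclic C1=C1' bond of the quinone methide (Ar2-6 participation of ring A). C1 is the only new stereocentre and is set by C2 and C3: in the chair-like transition state both methyl groups and the quinone methide ring lie pseudo-equatorial, which should give the all-trans (1S,2S,3R) tetralin, also the more stable C1 epimer. Three selectivities are needed: which benzylic carbon is oxidised (only ring B has a free OH, and ring A as a benzyl ether cannot form a quinone methide), which carbon of ring A attacks (the position para to its OMe is activated and open, while the position between CH2 and OMe is crowded), and no second oxidation at the doubly benzylic C1–H of 11 (the oxidant has left the flask before 11 forms).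

**Step 7**
Reactants: 11 tetralin phenol; 12 ethyl (S)-lactate
Product: 13 ethyl (2R)-2-{4-[(1S,2S,3R)-7-(benzyloxy)-6-methoxy-2,3-dimethyl-1,2,3,4-tetrahydronaphthalen-1-yl]-2-methoxyphenoxy}propanoate
Conditions: PPh3, DIAD, THF, 0 °C → rt
Reagents that add atoms: none
Why: Mitsunobu etherification: the only acidic OH of 11 displaces the activated lactate oxygen by SN2 with inversion, which turns the (S)-centre of 12 into the (R)-configured C8''.

**Step 8**
Reactants: 13 ester; 7 Grignard reagent (fresh solution made from 6 and Mg as in step 4)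
Product: 15 (2R)-1-[4-(benzyloxy)-3-methoxyphenyl]-2-{4-[(1S,2S,3R)-7-(benzyloxy)-6-methoxy-2,3-dimethyl-1,2,3,4-tetrahydronaphthalen-1-yl]-2-methoxyphenoxy}propan-1-one, via Weinreb amide 14 (not isolated)
Conditions: MeONHMe·HCl, i-PrMgCl, THF, −20 °C; then 7, −20 → 0 °C; aq. NH4Cl
Reagents that add atoms: N,O-dimethylhydroxylamine hydrochloride, CNOC.Cl (its atoms are held only in 14)
Why: Weinreb ketone synthesis run in one pot: the magnesium amide turns the ester into 14, whose chelated tetrahedral adduct with 7 survives until the quench and so stops at the ketone, and at low temperature C8'' is not enolised.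

**Step 9**
Reactants: 15 ketone
Product: 16 (1S,2R)-1-[4-(benzyloxy)-3-methoxyphenyl]-2-{4-[(1S,2S,3R)-7-(benzyloxy)-6-methoxy-2,3-dimethyl-1,2,3,4-tetrahydronaphthalen-1-yl]-2-methoxyphenoxy}propan-1-ol
Conditions: Zn(BH4)2, Et2O–CH2Cl2, −40 → 0 °C
Reagents that add atoms: none
Why: Chelation-controlled (Cram chelate) reduction: Zn(II) ties the ketone oxygen to the C8'' aryloxy oxygen, aided by the neighbouring OMe of ring B, and hydride enters from the side of the C8'' hydrogen, which should set C7'' as S (erythro).

**Step 10**
Reactants: 16 dibenzyl ether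
Product: 17 target, CID53359464
Conditions: H2 (1 atm), 10% Pd/C, EtOAc–EtOH, rt, neutral
Reagents that add atoms: none
Why: Neutral catalytic hydrogenolysis removes both aryl benzyl ethers faster than it touches the secondary benzylic alcohol, the alkyl aryl ether or any stereocentre.

**Compound list**
1 | (R)-4-benzyl-3-propanoyl-1,3-oxazolidin-2-one | CCC(=O)N1[C@H](Cc2ccccc2)COC1=O | starting material
2 | lithium (Z)-enolate of 1 | C/C=C(\[O-])N1[C@H](Cc2ccccc2)COC1=O.[Li+] | intermediate
3 | (2S,3S)-1,4-bis[(4R)-4-benzyl-2-oxo-1,3-oxazolidin-3-yl]-2,3-dimethylbutane-1,4-dione | O=C1OC[C@@H](Cc2ccccc2)N1C(=O)[C@@H](C)[C@H](C)C(=O)N1[C@H](Cc2ccccc2)COC1=O | intermediate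
4 | (2S,3S)-2,3-dimethylbutane-1,4-diol | OC[C@@H](C)[C@H](C)CO | intermediate
5 | (2S,3S)-2,3-dimethylbutane-1,4-diyl bis(4-methylbenzenesulfonate) | Cc1ccc(cc1)S(=O)(=O)OC[C@@H](C)[C@H](C)COS(=O)(=O)c1ccc(C)cc1 | intermediate
6 | 1-(benzyloxy)-4-bromo-2-methoxybenzene | COc1cc(Br)ccc1OCc1ccccc1 | starting material
7 | [4-(benzyloxy)-3-methoxyphenyl]magnesium bromide | COc1cc([Mg]Br)ccc1OCc1ccccc1 | intermediate
8 | (2R,3R)-1,4-bis[4-(benzyloxy)-3-methoxyphenyl]-2,3-dimethylbutane (dibenzyl ether of (8R,8'R)-dihydroguaiaretic acid) | COc1cc(C[C@@H](C)[C@H](C)Cc2ccc(OCc3ccccc3)c(OC)c2)ccc1OCc1ccccc1 | intermediate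
9 | 4-{(2R,3R)-4-[4-(benzyloxy)-3-methoxyphenyl]-2,3-dimethylbutyl}-2-methoxyphenol | COc1cc(C[C@@H](C)[C@H](C)Cc2ccc(O)c(OC)c2)ccc1OCc1ccccc1 | intermediate
10 | 4-{(2S,3R)-4-[4-(benzyloxy)-3-methoxyphenyl]-2,3-dimethylbutylidene}-2-methoxycyclohexa-2,5-dien-1-one (alkene geometry not defined) | COc1cc(C[C@@H](C)[C@H](C)C=C2C=CC(=O)C(OC)=C2)ccc1OCc1ccccc1 | intermediate
11 | 4-[(1S,2S,3R)-7-(benzyloxy)-6-methoxy-2,3-dimethyl-1,2,3,4-tetrahydronaphthalen-1-yl]-2-methoxyphenol | COc1cc(ccc1O)[C@H]1c2cc(OCc3ccccc3)c(OC)cc2C[C@@H](C)[C@@H]1C | intermediate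
12 | ethyl (S)-lactate | CCOC(=O)[C@H](C)O | starting material
13 | ethyl (2R)-2-aryloxypropanoate of 11 | CCOC(=O)[C@@H](C)Oc1ccc(cc1OC)[C@H]1c2cc(OCc3ccccc3)c(OC)cc2C[C@@H](C)[C@@H]1C | intermediate
14 | (2R)-N-methoxy-N-methyl-2-aryloxypropanamide of 11 | CON(C)C(=O)[C@@H](C)Oc1ccc(cc1OC)[C@H]1c2cc(OCc3ccccc3)c(OC)cc2C[C@@H](C)[C@@H]1C | intermediate
15 | (2R)-α-aryloxy ketone, rings A and C as benzyl ethers | COc1cc(ccc1OCc1ccccc1)C(=O)[C@@H](C)Oc1ccc(cc1OC)[C@H]1c2cc(OCc3ccccc3)c(OC)cc2C[C@@H](C)[C@@H]1C | intermediate
16 | (7''S,8''R)-erythro alcohol, rings A and C as benzyl ethers | COc1cc(ccc1OCc1ccccc1)[C@H](O)[C@@H](C)Oc1ccc(cc1OC)[C@H]1c2cc(OCc3ccccc3)c(OC)cc2C[C@@H](C)[C@@H]1C | intermediate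
17 | CID53359464 | COc1cc([C@H](O)[C@@H](C)Oc2ccc([C@H]3c4cc(O)c(OC)cc4C[C@@H](C)[C@@H]3C)cc2OC)ccc1O | target

**Total step count:** 10. **Longest linear sequence:** 10 steps (1 → 17); 6 and 12 are bought.

**Steps most likely to fail**

Step 6. On the silver surface, coupling of phenoxyl radicals at the free ortho position may compete with quinone methide formation. After protonation, proton loss from C2 (tautomerisation to the styrene) may outrun ring closure and erode the C2 configuration. The fallback separates oxidation from C–C bond formation. It sets out from 9. One equivalent of DDQ in MeOH–CH2Cl2 carries out the known benzylic methoxylation of 4-alkylphenols and traps the quinone methide as the benzylic methyl ether F1, a stable compound that is purified free of oxidant. BF3·OEt2 in CH2Cl2 at −78 °C then ionises this ether, and the same stereoconvergent Friedel–Crafts closure brings the route back at 11.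

Step 4. The double displacement at β-branched primary tosylates may be slow. That would leave room for attack of the Grignard reagent at sulfur and for its homocoupling. The fallback reverses the polarity of the coupling. It sets out from 5. A Finkelstein reaction (NaI, acetone, reflux) gives (2S,3S)-1,4-diiodo-2,3-dimethylbutane F2. Zinc dust with LiCl in THF inserts into both C–I bonds to give the bis(iodozinc) reagent F3. A Negishi coupling with two equivalents of aryl bromide 6 (Pd(OAc)2, SPhos) brings the route back at 8.

Step 9. The aryloxy oxygen is a weak donor, so chelation may be incomplete and the facial selectivity poor. The fallback replaces substrate control by catalyst control. It sets out from 15 and uses asymmetric transfer hydrogenation with RuCl[(R,R)-TsDPEN](p-cymene) in HCO2H–Et3N. There the contact of the catalyst with ring C fixes the hydride face, and the (R,R)-catalyst is expected to give the 7''S carbinol. It comes back at 16 and makes no new compound (F0).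

**Further compounds**
F1 | step 6 | 4-{(2S,3R)-4-[4-(benzyloxy)-3-methoxyphenyl]-1-methoxy-2,3-dimethylbutyl}-2-methoxyphenol (both C1 epimers) | COc1cc(C[C@@H](C)[C@H](C)C(OC)c2ccc(O)c(OC)c2)ccc1OCc1ccccc1
F2 | step 4 | (2S,3S)-1,4-diiodo-2,3-dimethylbutane | IC[C@@H](C)[C@H](C)CI
F3 | step 4 | [(2S,3S)-2,3-dimethylbutane-1,4-diyl]bis(iodozinc) | I[Zn]C[C@@H](C)[C@H](C)C[Zn]I
F0 | step 9 | none | none
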